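**Remark (assumption).** Diene 13 and its precursor 12 are treated as not purchasable and are made in steps 5–7. Locants: ring carbons C1–C6 (C1 bears the chain, C2 OAc, C3 OMe, C5 OH) and chain carbons C1′ (ArCH2), C2′ (stereocentre), C3′–C15′. The C2′ descriptor was assigned by CIP analysis of the given SMILES as (R).

## The problem

Target 17 is a benzene ring with four substituents: C1 carries the CH2 of a 2-acetoxypentadecyl chain, C2 an acetoxy group, C3 a methoxy group and C5 a free hydroxyl. The ring is a hydroquinone (oxygens on C2 and C5) whose hindered oxygen, flanked by the chain and by OMe, is acetylated while the open one is free. Direct acylation of the hydroquinone would give the opposite result. The only stereocentre, C2′, is a secondary acetate one carbon away from the ring. No other stereogenic element can control it, so it must be bought or set by a reagent. The aryl acetate does not tolerate base or nucleophiles, the electron-rich free phenol does not tolerate strong oxidants, and the homobenzylic acetate can be lost by β-elimination, so the last steps must be mild and non-basic. The feature that opens the plan is this: the oxygens on C3 and C5 are 1,3 to each other, and the C2 oxygen carries an acetyl group and is para to the C5 hydroxyl. If the acetyl carbon is imagined on C2 instead of on its oxygen (Baeyer–Villiger retron), the ring becomes a 2-acetylresorcinol monomethyl ether. Ring atoms C3–C4–C5–C6 of that ring are then the four carbons of a 1,1-dimethoxy-3-silyloxybutadiene, and C2 and C1 are the two sp carbons of an acetyl alkyne that already carries the chain.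

## Retrosynthesis

**17 ⇒ 16.** The C2–O bond of the aryl acetate is traced back to a C2–C(acetyl) bond (Baeyer–Villiger transform), giving ketone 16. Compared with acylating a C2 hydroxyl, the oxygen arrives already acetylated and only where the acetyl group sits, so the C5 hydroxyl never needs protection. Precursor 16 has one C–O bond fewer and a substitution pattern for which a direct ring synthesis exists. The forward reaction must favour aryl over methyl migration and tolerate a free phenol.

**16 ⇒ 8 + 13.** The ring bonds C1–C6 and C2–C3 are cut, which is a [4+2] cycloaddition followed by aromatisation. The neighbouring choice, acylating a preformed 3-methoxy-5-alkylphenol, would have to select among three open ring positions. Here the polarity of two acyclic partners dictates the regiochemistry. Ynone 8 is an open chain with one stereocentre and diene 13 is an achiral four-carbon unit. The ring, its four substituents and the OMe/OH distinction all arise in one step. The forward reaction must be regioselective and must leave the acetate and C2′ untouched.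

**8 ⇒ 6 + 7.** The C(sp)–C(acyl) bond is cut: terminal alkyne 6 is acylated with acetyl chloride 7 under Pd/Cu catalysis. Compared with adding an acetylide to an aldehyde and oxidising, this is one step and avoids strong base on an acetate. The acetyl group introduced here activates the dienophile, steers the regiochemistry and later becomes the C2 acetate.

**6 ⇒ 5 ⇒ 3 ⇒ 1 + 2.** The ester C–O bond leads to alcohol 5. The propargylic C–C bond leads to epoxide 4, which is formed in the flask from chlorohydrin 3. The C3′–C4′ bond leads to (R)-epichlorohydrin 1 and dodecyl Grignard reagent 2. The stereocentre is bought: C2 of 1 becomes C2′ and is never a reacting centre. This was preferred to an asymmetric propargylation of a C14 aldehyde because the configuration is then certain.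

**13 ⇒ 12 ⇒ 11 ⇒ 7 + 9.** The O–Si bond, the two C–OMe bonds and one C–C bond are cut in turn. Forward, these are enol silylation of 12, double vinylic substitution of 11 by methoxide, and acylation of 1,1-dichloroethene 9 with 7.

## Roads not taken

**Alternative 1:** The most obvious cut is the C1–C1′ bond. An aryl copper reagent from 5-(benzyloxy)-1-bromo-3-methoxy-2-(methoxymethoxy)benzene A1 opens epoxide 4 to give alcohol A2. Acetal removal, double acetylation and hydrogenolysis follow. The three oxygens of A1 must be put on and told apart one by one with two orthogonal protecting groups, and the hindered C2 hydroxyl is acetylated only after a deprotection. The key step makes a single C–C bond, and about half of a route of some ten linear steps is protecting-group work. The chosen plan uses no protecting group and sets the oxygen pattern while the ring is formed.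

**Alternative 2:** The biomimetic cut introduces the C2 oxygen late. Phenol A3, a 5-alkylresorcinol monomethyl ether, is oxidised para to its hydroxyl to methoxyquinone A4, which is reduced to hydroquinone A5 and acetylated. Acylation of A5 goes first to the unhindered C5 hydroxyl, the wrong one. Reaching 17 then needs peracetylation with selective hydrolysis or a protect/deprotect detour, plus handling of an air-sensitive quinone/hydroquinone pair. A3 itself still needs an aryl–epoxide coupling. In the chosen plan the oxygen is inserted at C2 already bearing its acetyl group.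

**Alternative 3:** A [3,3] cut of the C1–C1′ bond: allyl aryl ether A6 undergoes an aromatic Claisen rearrangement to 2-allylphenol A7. The methoxy group blocks the other ortho position, so the regiochemistry is clean. The rearrangement delivers only a three-carbon chain without a stereocentre. C2′ would then have to be created on a terminal alkene (epoxidation with kinetic resolution loses half the material), the C12 chain still has to be added, and the C5 oxygen needs a benzyl group on and off. The rearrangement solves the easiest bond and leaves both real problems open.

Key step: step 8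

## Route

**Step 1**
Reactants: 1 (R)-epichlorohydrin; 2 dodecylmagnesium bromide
Product: 3 (R)-1-chloropentadecan-2-ol
Conditions: CuI (10 mol%), THF, −40 → 0 °C; then cold 1 M HCl
Reagents that add atoms: none
Why: Copper-catalysed Grignard opening of the epoxide at its unsubstituted carbon (SN2) is faster than attack at the primary chloride; C2 of 1 is not a reacting centre, so the configuration is kept (descriptor R, since O > CH2Cl > CH2R).

**Step 2**
Reactants: 3 (R)-1-chloropentadecan-2-ol
Product: 5 (R)-heptadec-1-yn-4-ol, via (R)-2-tridecyloxirane 4 (not isolated)
Conditions: LiC≡CH·ethylenediamine (3.5 equiv), DMSO–THF, 0 °C → rt; then H2O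
Reagents that add atoms: lithium acetylide (ethylenediamine complex), [Li]C#C.NCCN
Why: The first equivalent of acetylide deprotonates the alcohol and the chloro alkoxide closes to epoxide 4 (intramolecular Williamson reaction, 3-exo-tet); the acetylide then opens 4 at the CH2 carbon (SN2 epoxide alkynylation), so the carbinol carbon is never substituted and stays (R).

**Step 3**
Reactants: 5 (R)-heptadec-1-yn-4-ol
Product: 6 (R)-heptadec-1-yn-4-yl acetate
Conditions: Ac2O, pyridine, DMAP (cat.), CH2Cl2, rt
Reagents that add atoms: acetic anhydride, CC(=O)OC(C)=O
Why: DMAP-catalysed O-acetylation of a secondary alcohol; the terminal alkyne is inert, and the chain acetate of the target is installed before any phenol exists.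

**Step 4**
Reactants: 6 (R)-heptadec-1-yn-4-yl acetate; 7 acetyl chloride
Product: 8 (R)-2-oxononadec-3-yn-6-yl acetate
Conditions: PdCl2(PPh3)2 (2 mol%), CuI (4 mol%), Et3N (1.5 equiv), THF, rt, exclusion of O2
Reagents that add atoms: none
Why: Acyl Sonogashira coupling of a terminal alkyne with an acid chloride gives the conjugated ynone under mild amine conditions that an acetate tolerates; no stereocentre is formed or touched.

**Step 5**
Reactants: 7 acetyl chloride; 9 1,1-dichloroethene
Product: 11 4,4-dichlorobut-3-en-2-one, via 4,4,4-trichlorobutan-2-one 10 (not isolated)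
Conditions: AlCl3 (1.1 equiv), CH2Cl2, 0 °C → rt; ice/dil. HCl; steam distillation
Reagents that add atoms: none
Why: Friedel–Crafts-type acylation of the alkene by the acylium ion gives the Markovnikov chloride adduct 10, which loses HCl on distillation to the conjugated β,β-dichlorovinyl ketone.

**Step 6**
Reactants: 11 4,4-dichlorobut-3-en-2-one
Product: 12 4,4-dimethoxybut-3-en-2-one
Conditions: NaOMe (2.1 equiv), MeOH, 0 °C → rt; filtration; distillation
Reagents that add atoms: sodium methoxide, [Na+].[O-]C
Why: Two successive conjugate addition–elimination reactions (vinylic substitution) of methoxide at the β-carbon of the enone replace both chlorides and give the acyl ketene acetal.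

**Step 7**
Reactants: 12 4,4-dimethoxybut-3-en-2-one
Product: 13 1,1-dimethoxy-3-(trimethylsilyloxy)buta-1,3-diene
Conditions: LDA, THF, −78 °C; TMSCl, −78 °C → rt; pentane, filtration, distillation
Reagents that add atoms: chlorotrimethylsilane, C[Si](C)(C)Cl
Why: Kinetic deprotonation of the methyl ketone (the only enolisable position) and O-silylation of the cross-conjugated enolate give the silyl enol ether; the work-up is non-aqueous because 13 hydrolyses easily.

**Step 8**
Reactants: 8 (R)-2-oxononadec-3-yn-6-yl acetate; 13 1,1-dimethoxy-3-(trimethylsilyloxy)buta-1,3-diene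
Product: 16 (R)-1-(2-acetyl-5-hydroxy-3-methoxyphenyl)pentadecan-2-yl acetate, via cyclohexadiene cycloadduct 14 (not isolated), via aryl trimethylsilyl ether 15 (not isolated)
Conditions: 13 (1.5 equiv), PhMe, 90–110 °C (sealed tube); then 0.5 M HCl, THF, 0 °C → rt
Reagents that add atoms: none
Why: Diels–Alder benzannulation: thermal normal-demand [4+2] of the electron-rich diene 13 with ynone 8, then aromatisation; the closest known type is the cycloaddition of 1,1-dialkoxy-3-silyloxybutadienes with 2-alkynoates, which gives 4-hydroxy-2-methoxy-6-alkylbenzoates. Bond formation is asynchronous: the CH2 terminus of 13, which has the largest HOMO coefficient because all three oxygens feed it, bonds to the β-carbon of the ynone (future C1), and the C(OMe)2 terminus bonds to the α-carbon (future C2). This places the acetyl group on C2 between the chain and the OMe-bearing C3, and the silyloxy carbon para to it as C5. The six-membered ring is closed by the suprafacial [4+2] itself; if the reaction goes stepwise, the second bond is a 6-(enolexo)-exo-trig attack of the allenolate on the dimethoxycarbenium carbon and ends in the same adduct 14. In 14, C3 is a ketal carbon and C6 a CH2, so 1,4-loss of methanol is the only path to the arene and leaves one OMe on C3 (15); dilute acid then frees the C5 hydroxyl. No stereocentre is formed, and C2′ lies two atoms from the alkyne, is not acidic and keeps its (R) configuration. The step needs regioselectivity (secured by the polarisation of both partners), reaction at C≡C instead of C=O (no Lewis acid is present) and aromatisation by methanol loss before ketal hydrolysis (acid and water are added only after heating).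

**Step 9**
Reactants: 16 (R)-1-(2-acetyl-5-hydroxy-3-methoxyphenyl)pentadecan-2-yl acetate
Product: 17 (R)-1-(2-acetoxy-5-hydroxy-3-methoxyphenyl)pentadecan-2-yl acetate
Conditions: mCPBA (1.2 equiv), Na2HPO4, CH2Cl2, 0 °C → rt; aq. Na2S2O3 work-up
Reagents that add atoms: 3-chloroperbenzoic acid, O=C(OO)c1cccc(Cl)c1
Why: Baeyer–Villiger oxidation: the peracid adds to the acetyl carbonyl, which its two ortho substituents twist out of conjugation, and the aryl group, made electron-rich by the para OH and ortho OMe, migrates in preference to methyl, inserting oxygen between C2 and the acetyl carbon; the chain acetate and C2′ are untouched and no base is present to cleave the new aryl acetate.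

## Compound list

1 | (R)-epichlorohydrin [(R)-2-(chloromethyl)oxirane] | ClC[C@H]1CO1 | starting material
2 | dodecylmagnesium bromide | CCCCCCCCCCCC[Mg]Br | starting material
3 | (R)-1-chloropentadecan-2-ol | CCCCCCCCCCCCC[C@@H](O)CCl | intermediate
4 | (R)-2-tridecyloxirane | CCCCCCCCCCCCC[C@@H]1CO1 | intermediate
5 | (R)-heptadec-1-yn-4-ol | CCCCCCCCCCCCC[C@@H](O)CC#C | intermediate
6 | (R)-heptadec-1-yn-4-yl acetate | CCCCCCCCCCCCC[C@H](CC#C)OC(C)=O | intermediate
7 | acetyl chloride | CC(=O)Cl | starting material
8 | (R)-2-oxononadec-3-yn-6-yl acetate | CCCCCCCCCCCCC[C@H](CC#CC(C)=O)OC(C)=O | intermediate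
9 | 1,1-dichloroethene | C=C(Cl)Cl | starting material
10 | 4,4,4-trichlorobutan-2-one | CC(=O)CC(Cl)(Cl)Cl | intermediate
11 | 4,4-dichlorobut-3-en-2-one | CC(=O)C=C(Cl)Cl | intermediate
12 | 4,4-dimethoxybut-3-en-2-one | CC(=O)C=C(OC)OC | intermediate
13 | 1,1-dimethoxy-3-(trimethylsilyloxy)buta-1,3-diene | C=C(O[Si](C)(C)C)C=C(OC)OC | intermediate
14 | (R)-1-[2-acetyl-3,3-dimethoxy-5-(trimethylsilyloxy)cyclohexa-1,4-dien-1-yl]pentadecan-2-yl acetate | CCCCCCCCCCCCC[C@H](CC1=C(C(C)=O)C(OC)(OC)C=C(O[Si](C)(C)C)C1)OC(C)=O | intermediate
15 | (R)-1-[2-acetyl-3-methoxy-5-(trimethylsilyloxy)phenyl]pentadecan-2-yl acetate | CCCCCCCCCCCCC[C@H](Cc1cc(O[Si](C)(C)C)cc(OC)c1C(C)=O)OC(C)=O | intermediate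
16 | (R)-1-(2-acetyl-5-hydroxy-3-methoxyphenyl)pentadecan-2-yl acetate | CCCCCCCCCCCCC[C@H](Cc1cc(O)cc(OC)c1C(C)=O)OC(C)=O | intermediate
17 | (R)-1-(2-acetoxy-5-hydroxy-3-methoxyphenyl)pentadecan-2-yl acetate (CNP0236046.1) | CCCCCCCCCCCCC[C@H](Cc1cc(O)cc(OC)c1OC(C)=O)OC(C)=O | target

## Step count and risk

Total step count: 9 (steps 1–9). Longest linear sequence: 6 (steps 1, 2, 3, 4, 8, 9); steps 5–7 form the three-step diene branch.

**Step 8 (key step).** The most likely failure is consumption of the partners before they combine. The ketene-acetal diene can be protodesilylated or hydrolysed by traces of acid. The ynone can isomerise from propargyl to allenyl on heating and lose acetic acid across C1′–C2′. A stepwise Michael pathway can also stall at open-chain adducts. The fallback sets out from 8 and returns at 16; it uses a more robust purchasable diene and differentiates the two oxygens afterwards by chelation. Heating 8 with 1-methoxy-1,3-bis(trimethylsilyloxy)buta-1,3-diene in toluene should give (R)-1-[2-acetyl-3-methoxy-3,5-bis(trimethylsilyloxy)cyclohexa-1,4-dien-1-yl]pentadecan-2-yl acetate F1 (epimer mixture at the ketal carbon, not isolated). Dilute acid should strip methanol and both silyl groups from it to give (R)-1-(2-acetyl-3,5-dihydroxyphenyl)pentadecan-2-yl acetate F2. The C5 hydroxyl, which is not hydrogen-bonded to the ketone, should be benzylated selectively (BnBr, K2CO3, acetone) to give (R)-1-[2-acetyl-5-(benzyloxy)-3-hydroxyphenyl]pentadecan-2-yl acetate F3. Methylation of the chelated C3 hydroxyl (MeI, K2CO3, DMF, 40 °C) should give (R)-1-[2-acetyl-5-(benzyloxy)-3-methoxyphenyl]pentadecan-2-yl acetate F4. Hydrogenolysis (H2 1 atm, Pd/C, EtOAc), stopped once the benzyl group is gone, should give 16.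

**Step 9.** The most likely failure is electrophilic oxidation of the free, electron-rich phenol ring by the peracid (ring hydroxylation and then quinone formation), which competes with the slower addition to the hindered ketone. The fallback sets out from 16 and returns at 17 with the phenol masked during the oxidation. Benzylation (BnBr, K2CO3, acetone) should give (R)-1-[2-acetyl-5-(benzyloxy)-3-methoxyphenyl]pentadecan-2-yl acetate F4. Baeyer–Villiger oxidation of this aryl ether (mCPBA, CH2Cl2) should give (R)-1-[2-acetoxy-5-(benzyloxy)-3-methoxyphenyl]pentadecan-2-yl acetate F5. Hydrogenolysis (H2, Pd/C, EtOAc) should remove the benzyl group without touching either acetate and give 17.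

**Step 4.** Acetyl chloride can be lost as ketene by dehydrochlorination with triethylamine. The amine can also deprotonate the γ-position (C5) of the ynone product, which triggers isomerisation or elimination of acetic acid. The fallback sets out from 5 and returns at 8 by polar acylation before the acetate is present. The dianion of 5 (n-BuLi 2.1 equiv, THF, −78 °C) with N-methoxy-N-methylacetamide should give (R)-6-hydroxynonadec-3-yn-2-one F6. Non-basic acetylation (Ac2O, Sc(OTf)3 cat., MeCN, 0 °C) should give 8.

**Step 2.** In the one-flask sequence the epoxide formed in situ can be opened by alkoxide (oligomerisation) in competition with the acetylide, and ring closure can be incomplete. The fallback sets out from 3 and returns at 5 with the epoxide isolated and opened under Lewis-acid activation. Ring closure (NaOH, H2O/Et2O) should give 4 as an isolated compound. Opening with lithium trimethylsilylacetylide and BF3·OEt2 (THF, −78 °C) should give (R)-1-(trimethylsilyl)heptadec-1-yn-4-ol F7. Desilylation (K2CO3, MeOH) should give 5.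

## Further compounds

F1 | step 8 | (R)-1-[2-acetyl-3-methoxy-3,5-bis(trimethylsilyloxy)cyclohexa-1,4-dien-1-yl]pentadecan-2-yl acetate | CCCCCCCCCCCCC[C@H](CC1=C(C(C)=O)C(OC)(O[Si](C)(C)C)C=C(O[Si](C)(C)C)C1)OC(C)=O
F2 | step 8 | (R)-1-(2-acetyl-3,5-dihydroxyphenyl)pentadecan-2-yl acetate | CCCCCCCCCCCCC[C@H](Cc1cc(O)cc(O)c1C(C)=O)OC(C)=O
F3 | step 8 | (R)-1-[2-acetyl-5-(benzyloxy)-3-hydroxyphenyl]pentadecan-2-yl acetate | CCCCCCCCCCCCC[C@H](Cc1cc(OCc2ccccc2)cc(O)c1C(C)=O)OC(C)=O
F4 | step 8 | (R)-1-[2-acetyl-5-(benzyloxy)-3-methoxyphenyl]pentadecan-2-yl acetate | CCCCCCCCCCCCC[C@H](Cc1cc(OCc2ccccc2)cc(OC)c1C(C)=O)OC(C)=O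
F5 | step 9 | (R)-1-[2-acetoxy-5-(benzyloxy)-3-methoxyphenyl]pentadecan-2-yl acetate | CCCCCCCCCCCCC[C@H](Cc1cc(OCc2ccccc2)cc(OC)c1OC(C)=O)OC(C)=O
F6 | step 4 | (R)-6-hydroxynonadec-3-yn-2-one | CCCCCCCCCCCCC[C@@H](O)CC#CC(C)=O
F7 | step 2 | (R)-1-(trimethylsilyl)heptadec-1-yn-4-ol | CCCCCCCCCCCCC[C@@H](O)CC#C[Si](C)(C)C
A1 | alternative 1 | 5-(benzyloxy)-1-bromo-3-methoxy-2-(methoxymethoxy)benzene | COCOc1c(Br)cc(OCc2ccccc2)cc1OC
A2 | alternative 1 | (R)-1-[5-(benzyloxy)-3-methoxy-2-(methoxymethoxy)phenyl]pentadecan-2-ol | CCCCCCCCCCCCC[C@@H](O)Cc1cc(OCc2ccccc2)cc(OC)c1OCOC
A3 | alternative 2 | (R)-1-(3-hydroxy-5-methoxyphenyl)pentadecan-2-yl acetate | CCCCCCCCCCCCC[C@H](Cc1cc(O)cc(OC)c1)OC(C)=O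
A4 | alternative 2 | (R)-1-(5-methoxy-3,6-dioxocyclohexa-1,4-dien-1-yl)pentadecan-2-yl acetate | CCCCCCCCCCCCC[C@H](CC1=CC(=O)C=C(OC)C1=O)OC(C)=O
A5 | alternative 2 | (R)-1-(2,5-dihydroxy-3-methoxyphenyl)pentadecan-2-yl acetate | CCCCCCCCCCCCC[C@H](Cc1cc(O)cc(OC)c1O)OC(C)=O
A6 | alternative 3 | 1-(allyloxy)-4-(benzyloxy)-2-methoxybenzene | C=CCOc1ccc(OCc2ccccc2)cc1OC
A7 | alternative 3 | 2-allyl-4-(benzyloxy)-6-methoxyphenol | C=CCc1cc(OCc2ccccc2)cc(OC)c1O
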